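The route rests on disconnecting ring A of the hexahydroindene at C7–C7a and C5–C6. Its lone double bond, C3a=C4, sits where a [4+2] addition to a C7a=C3a–C4=C5 diene must put it, and one C7 methyl can come from a carbonyl tethered to an oxygen on C2 of ring B. In one operation the tethered methacrylate closes ring A and a bridging δ-lactone, joins the adjacent quaternary carbons C7 and C7a, and places the C7a methyl cis to the C1 methyl, because the C2 oxygen lies on the allyl face. The precursor is the methacrylate of (1R,2S)-2-allyl-2,3-dimethyl-4-vinylcyclopent-3-en-1-ol, a 2-methyl-1-vinylcyclopentene.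

Key step: step 9

Assumption: a ketoreductase that reduces dione 3 to the (2R,3R)-ketol (hydroxyl cis to allyl) is taken to be available from a commercial enzyme panel; the enantiomeric (2S,3S) selectivity is the one long known from microbial reduction.

Numbering: bicyclic compounds are numbered as indenes (C1 to C7a); ring A is the six-membered ring and ring B the five-membered ring. Enol ethers 18 to 24 are carried as E/Z mixtures at the exocyclic C2 double bond.

Step 1
Reactants: 1 2-methylcyclopentane-1,3-dione; 2 allyl bromide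
Product: 3 2-allyl-2-methylcyclopentane-1,3-dione
Conditions: NaOH (1 M aq.), rt
Reagents that add atoms: none
Why: C-alkylation of the 1,3-diketone enolate with a soft allylic bromide in aqueous base is a standard route to the 2,2-disubstituted dione; the new quaternary carbon is still prochiral, so no stereocentre is set.

Step 2
Reactants: 3 2-allyl-2-methylcyclopentane-1,3-dione
Product: 4 (2R,3R)-2-allyl-3-hydroxy-2-methylcyclopentan-1-one (hydroxyl cis to allyl)
Conditions: ketoreductase (panel-selected), NADP+ (cat.), i-PrOH, phosphate buffer pH 7, 30 °C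
Reagents that add atoms: none
Why: Enzymatic desymmetrising ketone reduction: the enzyme selects one of the two enantiotopic carbonyls and one of its faces, so a single hydride transfer from NADPH should fix both the carbinol carbon (R) and the quaternary carbon (R), and the neutral pH spares the retro-aldol-prone ketol.

Step 3
Reactants: 4 (2R,3R)-2-allyl-3-hydroxy-2-methylcyclopentan-1-one
Product: 5 (2R,3R)-2-allyl-3-[(tert-butyldiphenylsilyl)oxy]-2-methylcyclopentan-1-one
Conditions: TBDPSCl, imidazole, DMAP (cat.), DMF, 40 °C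
Reagents that add atoms: tert-butyl(chloro)diphenylsilane, CC(C)(C)[Si](Cl)(c1ccccc1)c1ccccc1
Why: Imidazole-mediated silylation of the secondary alcohol; a bulky silyl ether is preferred to an ester because siloxide is a poor leaving group for vinylogous β-elimination from the enal of steps 4 and 5 and the group tolerates the acidic Vilsmeier medium.

Step 4
Reactants: 5 (2R,3R)-2-allyl-3-[(tert-butyldiphenylsilyl)oxy]-2-methylcyclopentan-1-one
Product: 7 (3R,4R)-3-allyl-2-bromo-4-[(tert-butyldiphenylsilyl)oxy]-3-methylcyclopent-1-ene-1-carbaldehyde, via bromo-vinyl iminium bromide 6 (not isolated)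
Conditions: PBr3, DMF, CH2Cl2, 0 °C → rt; then ice–water
Reagents that add atoms: N,N-dimethylformamide, CN(C)C=O; phosphorus tribromide, BrP(Br)Br; water, O
Why: Vilsmeier–Arnold bromoformylation: the ketone can enolise only toward its CH2 side (the other α-carbon is quaternary), the enol is formylated by the bromoiminium salt and bromide replaces the activated oxygen, so hydrolysis should give a single β-bromo enal with both stereocentres untouched.

Step 5
Reactants: 7 (3R,4R)-3-allyl-2-bromo-4-[(tert-butyldiphenylsilyl)oxy]-3-methylcyclopent-1-ene-1-carbaldehyde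
Product: 8 (3S,4R)-3-allyl-4-[(tert-butyldiphenylsilyl)oxy]-2,3-dimethylcyclopent-1-ene-1-carbaldehyde
Conditions: MeB(OH)2, PdCl2(dppf) (cat.), K3PO4, dioxane/H2O, 80 °C
Reagents that add atoms: methylboronic acid, CB(O)O
Why: Suzuki–Miyaura methylation; the β-bromo enal is a vinylogous acyl bromide that undergoes oxidative addition readily despite the neighbouring quaternary carbon, and transmetalation from the boronate delivers the future C7a methyl.

Step 6
Reactants: 8 (3S,4R)-3-allyl-4-[(tert-butyldiphenylsilyl)oxy]-2,3-dimethylcyclopent-1-ene-1-carbaldehyde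
Product: 9 tert-butyl{[(1R,2S)-2-allyl-2,3-dimethyl-4-vinylcyclopent-3-en-1-yl]oxy}diphenylsilane
Conditions: Ph3PCH3Br, KN(SiMe3)2, THF, 0 °C; then 8, −78 °C → rt
Reagents that add atoms: methyltriphenylphosphonium bromide, C[P+](c1ccccc1)(c1ccccc1)c1ccccc1.[Br-]
Why: Wittig methylenation of an unhindered conjugated aldehyde with the non-stabilised ylide should give the 1-vinylcyclopentene diene without touching the silyl ether.

Step 7
Reactants: 9 tert-butyl{[(1R,2S)-2-allyl-2,3-dimethyl-4-vinylcyclopent-3-en-1-yl]oxy}diphenylsilane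
Product: 10 (1R,2S)-2-allyl-2,3-dimethyl-4-vinylcyclopent-3-en-1-ol
Conditions: Bu4NF, THF, rt → 40 °C
Reagents that add atoms: none
Why: Fluoride-induced cleavage of the Si–O bond (desilylation) frees the hydroxyl with retention, the hydrocarbon diene being inert to fluoride.

Step 8
Reactants: 10 (1R,2S)-2-allyl-2,3-dimethyl-4-vinylcyclopent-3-en-1-ol; 11 methacryloyl chloride
Product: 12 (1R,2S)-2-allyl-2,3-dimethyl-4-vinylcyclopent-3-en-1-yl 2-methylprop-2-enoate (ester oxygen cis to allyl)
Conditions: Et3N, DMAP (cat.), CH2Cl2, 0 °C → rt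
Reagents that add atoms: none
Why: DMAP-catalysed O-acylation of the hindered secondary alcohol by the acid chloride installs the dienophile without affecting the configuration at the carbinol carbon.

Step 9
Reactants: 12 (1R,2S)-2-allyl-2,3-dimethyl-4-vinylcyclopent-3-en-1-yl 2-methylprop-2-enoate
Product: 13 1-allyl-2-hydroxy-1,7,7a-trimethyl-2,3,5,6,7,7a-hexahydro-1H-indene-7-carboxylic acid 7,2-lactone (C2–O cis to allyl; C7a methyl cis to C1 methyl)
Conditions: MeAlCl2 (1.2 equiv), CH2Cl2, −78 → −20 °C; then 1 M HCl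
Reagents that add atoms: none
Why: MeAlCl2 binds the ester carbonyl and the methacrylate adds across the C7a=C3a–C4=C5 diene in a concerted but strongly asynchronous [4+2] reaction, in which the unsubstituted terminus C5 bonds to the β-carbon C6 first and the tertiary allyl-cation character developing at C7a then closes onto C7, so the bond between the two fully substituted carbons forms late and intramolecularly. The closest known reaction type is the type 1 intramolecular Diels–Alder reaction of dienyl acrylates through an ester tether, which gives lactone-fused cyclohexenes on heating or with alkylaluminium chlorides. Ring A closes through the cycloaddition itself (bonds C7–C7a and C5–C6, new double bond C3a=C4), and the six-membered lactone closes at the same time as the tether C2–O–C(=O)–C7 is drawn across C1 into a 2-oxabicyclo[3.2.1]octanone, with the carbonyl endo beneath C3a. C7a is controlled by the tether, because the C2 oxygen sits on the allyl face and C7 can reach C7a only there, which leaves the C7a methyl cis to the C1 methyl; C7 can adopt only one configuration inside the bridged lactone and is erased in step 11. The step needs facial selectivity against the steric preference and a single regiochemistry, and both are secured by the short tether, which cannot span the other face or the other orientation. The Lewis acid allows reaction below 0 °C, so that the 1,5-diene made up of the C1 allyl group and C7a=C3a cannot enter a Cope rearrangement as it might on thermolysis.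

Step 10
Reactants: 13 bridged lactone
Product: 14 lactol of 13 (C7–CH(OH)–O–C2 hemiacetal, anomer mixture)
Conditions: i-Bu2AlH (1.2 equiv), CH2Cl2, −78 °C; aq. potassium sodium tartrate
Reagents that add atoms: none
Why: Partial reduction of a lactone with i-Bu2AlH at −78 °C stops at the aluminium hemiacetal of the hindered carbonyl on quaternary C7 and should give the lactol on work-up, the alkenes being inert.

Step 11
Reactants: 14 lactol
Product: 16 (1S,2R,7aS)-1-allyl-1,7,7,7a-tetramethyl-2,3,5,6,7,7a-hexahydro-1H-inden-2-ol, via hydroxy aldehyde hydrazone 15 (not isolated)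
Conditions: N2H4·H2O, KOH, diethylene glycol, 130 °C, then 200 °C
Reagents that add atoms: none
Why: Wolff–Kishner reduction in its Huang-Minlon form acts on the ring-opened hydroxy aldehyde of the lactol: the non-enolisable aldehyde on C7 forms the hydrazone, base-mediated loss of N2 turns it into the second C7 methyl and leaves the C2 hydroxyl free, and unactivated alkenes survive hot KOH.

Step 12
Reactants: 16 (1S,2R,7aS)-1-allyl-1,7,7,7a-tetramethyl-2,3,5,6,7,7a-hexahydro-1H-inden-2-ol
Product: 17 (1S,7aS)-1-allyl-1,7,7,7a-tetramethyl-1,3,5,6,7,7a-hexahydro-2H-inden-2-one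
Conditions: Dess–Martin periodinane, pyridine, CH2Cl2, 0 °C → rt
Reagents that add atoms: none
Why: Dess–Martin oxidation of the hindered secondary alcohol under buffered, non-enolising conditions should give the β,γ-unsaturated ketone without moving C3a=C4 into conjugation.

Step 13
Reactants: 17 (1S,7aS)-1-allyl-1,7,7,7a-tetramethyl-1,3,5,6,7,7a-hexahydro-2H-inden-2-one
Product: 18 (1S,7aS)-1-allyl-2-(methoxymethylidene)-1,7,7,7a-tetramethyl-2,3,5,6,7,7a-hexahydro-1H-indene (E/Z mixture)
Conditions: Ph3P(CH2OMe)Cl, KN(SiMe3)2, THF, 0 °C; then 17, 0 → 50 °C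
Reagents that add atoms: (methoxymethyl)triphenylphosphonium chloride, COC[P+](c1ccccc1)(c1ccccc1)c1ccccc1.[Cl-]
Why: Wittig reaction with the methoxymethylene ylide, a standard one-carbon homologation of cyclopentanones flanked by a quaternary carbon (17-keto steroids are the model), gives the enol ether as a base- and hydride-stable masked aldehyde whose double-bond geometry is irrelevant.

Step 14
Reactants: 18 enol ether
Product: 20 3-[(1S,7aS)-2-(methoxymethylidene)-1,7,7,7a-tetramethyl-2,3,5,6,7,7a-hexahydro-1H-inden-1-yl]propan-1-ol, via B-alkyl 9-BBN adduct 19 (not isolated)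
Conditions: 9-BBN (1.2 equiv), THF, 0 °C → rt; then NaOH (3 M aq.), H2O2 (30%), 0 °C
Reagents that add atoms: hydrogen peroxide, OO
Why: Hydroboration–oxidation: 9-BBN adds anti-Markovnikov to the monosubstituted allyl alkene far faster than to the trisubstituted ring A alkene or to the enol ether, whose boron-accepting carbon C2 is fully substituted, and alkaline peroxide converts the C–B bond into the primary alcohol.

Step 15
Reactants: 20 primary alcohol
Product: 21 3-[(1S,7aS)-2-(methoxymethylidene)-1,7,7,7a-tetramethyl-2,3,5,6,7,7a-hexahydro-1H-inden-1-yl]propanal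
Conditions: Dess–Martin periodinane, pyridine, CH2Cl2, 0 °C
Reagents that add atoms: none
Why: Dess–Martin oxidation of the primary alcohol, buffered with pyridine so that the acid-labile enol ether survives, should stop cleanly at the aldehyde.

Step 16
Reactants: 21 aldehyde
Product: 22 ethyl (2Z)-5-[(1S,7aS)-2-(methoxymethylidene)-1,7,7,7a-tetramethyl-2,3,5,6,7,7a-hexahydro-1H-inden-1-yl]-2-methylpent-2-enoate
Conditions: (CF3CH2O)2P(O)CH(Me)CO2Et, KN(SiMe3)2, 18-crown-6, THF, −78 °C
Reagents that add atoms: ethyl 2-[bis(2,2,2-trifluoroethoxy)phosphoryl]propanoate, CCOC(=O)C(C)P(=O)(OCC(F)(F)F)OCC(F)(F)F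
Why: Still–Gennari variant of the Horner–Wadsworth–Emmons olefination: with the bis(trifluoroethyl) phosphonate and a crown-ether-separated potassium ion the kinetically formed adduct eliminates faster than it equilibrates, which should give the (Z)-2-methyl enoate with the ester cis to the chain.

Step 17
Reactants: 22 (Z)-enoate
Product: 23 (2Z)-5-[(1S,7aS)-2-(methoxymethylidene)-1,7,7,7a-tetramethyl-2,3,5,6,7,7a-hexahydro-1H-inden-1-yl]-2-methylpent-2-en-1-ol
Conditions: i-Bu2AlH (2.5 equiv), CH2Cl2, −78 °C; aq. potassium sodium tartrate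
Reagents that add atoms: none
Why: 1,2-Reduction of the enoate with i-Bu2AlH gives the allylic alcohol with the Z geometry preserved, the enol ether and the ring alkene being inert to the hydride.

Step 18
Reactants: 23 (Z)-allylic alcohol
Product: 24 (2Z)-5-[(1S,7aS)-2-(methoxymethylidene)-1,7,7,7a-tetramethyl-2,3,5,6,7,7a-hexahydro-1H-inden-1-yl]-2-methylpent-2-en-1-yl acetate
Conditions: Ac2O, pyridine, DMAP (cat.), CH2Cl2, 0 °C → rt
Reagents that add atoms: acetic anhydride, CC(=O)OC(C)=O
Why: DMAP-catalysed acetylation of the unhindered primary allylic alcohol is routine and, being basic, leaves the enol ether untouched.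

Step 19
Reactants: 24 enol ether acetate
Product: 26 (2Z)-5-[(1R,2S,7aS)-2-formyl-1,7,7,7a-tetramethyl-2,3,5,6,7,7a-hexahydro-1H-inden-1-yl]-2-methylpent-2-en-1-yl acetate, via C2-epimeric aldehyde 25 (not isolated)
Conditions: 1 M HCl, THF, 0 °C → rt; then DBU (cat.), CH2Cl2, rt
Reagents that add atoms: water, O
Why: Acid hydrolysis of the enol ether (protonation at C2, then collapse of the hemiacetal) unmasks the aldehyde, and amine-base enolisation should then equilibrate C2 to the more stable epimer, in which the formyl group lies on the face of the C1 and C7a methyls and avoids the C1 chain and the C7 methyl beneath ring B (the bias that favours 17β-acyl groups in steroid D rings), while the allylic acetate tolerates dilute acid and DBU.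

Step 20
Reactants: 26 aldehyde
Product: 27 (1R,2S,7aS)-1-[(3Z)-5-(acetyloxy)-4-methylpent-3-en-1-yl]-1,7,7,7a-tetramethyl-2,3,5,6,7,7a-hexahydro-1H-indene-2-carboxylic acid (CNP0289983.1)
Conditions: NaClO2, NaH2PO4, 2-methylbut-2-ene, t-BuOH/H2O, 0 °C → rt
Reagents that add atoms: sodium chlorite, [Na+].[O-]Cl=O
Why: Pinnick oxidation turns the aldehyde into the carboxylic acid under mildly acidic conditions that do not epimerise C2, with 2-methylbut-2-ene scavenging HOCl so that the alkenes and the acetate are untouched.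

Compound list
1 | 2-methylcyclopentane-1,3-dione | CC1C(=O)CCC1=O | starting material
2 | allyl bromide | C=CCBr | starting material
3 | 2-allyl-2-methylcyclopentane-1,3-dione | C=CCC1(C)C(=O)CCC1=O | intermediate
4 | (2R,3R)-2-allyl-3-hydroxy-2-methylcyclopentan-1-one | C=CC[C@]1(C)[C@H](O)CCC1=O | intermediate
5 | (2R,3R)-2-allyl-3-[(tert-butyldiphenylsilyl)oxy]-2-methylcyclopentan-1-one | C=CC[C@]1(C)[C@H](O[Si](c2ccccc2)(c2ccccc2)C(C)(C)C)CCC1=O | intermediate
6 | N-{[(3R,4R)-3-allyl-2-bromo-4-[(tert-butyldiphenylsilyl)oxy]-3-methylcyclopent-1-en-1-yl]methylidene}-N-methylmethanaminium bromide (not isolated) | C=CC[C@]1(C)[C@H](O[Si](c2ccccc2)(c2ccccc2)C(C)(C)C)CC(C=[N+](C)C)=C1Br.[Br-] | intermediate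
7 | (3R,4R)-3-allyl-2-bromo-4-[(tert-butyldiphenylsilyl)oxy]-3-methylcyclopent-1-ene-1-carbaldehyde | C=CC[C@]1(C)[C@H](O[Si](c2ccccc2)(c2ccccc2)C(C)(C)C)CC(C=O)=C1Br | intermediate
8 | (3S,4R)-3-allyl-4-[(tert-butyldiphenylsilyl)oxy]-2,3-dimethylcyclopent-1-ene-1-carbaldehyde | C=CC[C@]1(C)[C@H](O[Si](c2ccccc2)(c2ccccc2)C(C)(C)C)CC(C=O)=C1C | intermediate
9 | tert-butyl{[(1R,2S)-2-allyl-2,3-dimethyl-4-vinylcyclopent-3-en-1-yl]oxy}diphenylsilane | C=CC[C@]1(C)[C@H](O[Si](c2ccccc2)(c2ccccc2)C(C)(C)C)CC(C=C)=C1C | intermediate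
10 | (1R,2S)-2-allyl-2,3-dimethyl-4-vinylcyclopent-3-en-1-ol | C=CC[C@]1(C)[C@H](O)CC(C=C)=C1C | intermediate
11 | methacryloyl chloride | CC(=C)C(=O)Cl | starting material
12 | (1R,2S)-2-allyl-2,3-dimethyl-4-vinylcyclopent-3-en-1-yl 2-methylprop-2-enoate | C=CC[C@]1(C)[C@H](OC(=O)C(C)=C)CC(C=C)=C1C | intermediate
13 | 1-allyl-2-hydroxy-1,7,7a-trimethyl-2,3,5,6,7,7a-hexahydro-1H-indene-7-carboxylic acid 7,2-lactone (C2–O cis to allyl, C7a methyl cis to C1 methyl) | C=CC[C@]1(C)[C@H]2CC3=CCC[C@](C)(C(=O)O2)[C@@]31C | intermediate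
14 | lactol of 13 (hemiacetal carbon on C7, anomer mixture) | C=CC[C@]1(C)[C@H]2CC3=CCC[C@](C)(C(O)O2)[C@@]31C | intermediate
15 | hydrazone of 1-allyl-2-hydroxy-1,7,7a-trimethyl-2,3,5,6,7,7a-hexahydro-1H-indene-7-carbaldehyde (not isolated) | C=CC[C@]1(C)[C@H](O)CC2=CCC[C@](C)(C=NN)[C@@]21C | intermediate
16 | (1S,2R,7aS)-1-allyl-1,7,7,7a-tetramethyl-2,3,5,6,7,7a-hexahydro-1H-inden-2-ol | C=CC[C@]1(C)[C@H](O)CC2=CCCC(C)(C)[C@@]21C | intermediate
17 | (1S,7aS)-1-allyl-1,7,7,7a-tetramethyl-1,3,5,6,7,7a-hexahydro-2H-inden-2-one | C=CC[C@]1(C)C(=O)CC2=CCCC(C)(C)[C@@]21C | intermediate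
18 | (1S,7aS)-1-allyl-2-(methoxymethylidene)-1,7,7,7a-tetramethyl-2,3,5,6,7,7a-hexahydro-1H-indene (E/Z mixture) | C=CC[C@]1(C)C(=COC)CC2=CCCC(C)(C)[C@@]21C | intermediate
19 | 9-{3-[(1S,7aS)-2-(methoxymethylidene)-1,7,7,7a-tetramethyl-2,3,5,6,7,7a-hexahydro-1H-inden-1-yl]propyl}-9-borabicyclo[3.3.1]nonane (not isolated) | C(CCB3C4CCCC3CCC4)[C@]1(C)C(=COC)CC2=CCCC(C)(C)[C@@]21C | intermediate
20 | 3-[(1S,7aS)-2-(methoxymethylidene)-1,7,7,7a-tetramethyl-2,3,5,6,7,7a-hexahydro-1H-inden-1-yl]propan-1-ol | OCCC[C@]1(C)C(=COC)CC2=CCCC(C)(C)[C@@]21C | intermediate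
21 | 3-[(1S,7aS)-2-(methoxymethylidene)-1,7,7,7a-tetramethyl-2,3,5,6,7,7a-hexahydro-1H-inden-1-yl]propanal | O=CCC[C@]1(C)C(=COC)CC2=CCCC(C)(C)[C@@]21C | intermediate
22 | ethyl (2Z)-5-[(1S,7aS)-2-(methoxymethylidene)-1,7,7,7a-tetramethyl-2,3,5,6,7,7a-hexahydro-1H-inden-1-yl]-2-methylpent-2-enoate | CCOC(=O)/C(C)=C\CC[C@]1(C)C(=COC)CC2=CCCC(C)(C)[C@@]21C | intermediate
23 | (2Z)-5-[(1S,7aS)-2-(methoxymethylidene)-1,7,7,7a-tetramethyl-2,3,5,6,7,7a-hexahydro-1H-inden-1-yl]-2-methylpent-2-en-1-ol | OC/C(C)=C\CC[C@]1(C)C(=COC)CC2=CCCC(C)(C)[C@@]21C | intermediate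
24 | (2Z)-5-[(1S,7aS)-2-(methoxymethylidene)-1,7,7,7a-tetramethyl-2,3,5,6,7,7a-hexahydro-1H-inden-1-yl]-2-methylpent-2-en-1-yl acetate | CC(=O)OC/C(C)=C\CC[C@]1(C)C(=COC)CC2=CCCC(C)(C)[C@@]21C | intermediate
25 | (2Z)-5-[(1R,2R,7aS)-2-formyl-1,7,7,7a-tetramethyl-2,3,5,6,7,7a-hexahydro-1H-inden-1-yl]-2-methylpent-2-en-1-yl acetate (C2 epimer, formyl cis to the C1 chain; not isolated) | CC(=O)OC/C(C)=C\CC[C@]1(C)[C@H](C=O)CC2=CCCC(C)(C)[C@@]21C | intermediate
26 | (2Z)-5-[(1R,2S,7aS)-2-formyl-1,7,7,7a-tetramethyl-2,3,5,6,7,7a-hexahydro-1H-inden-1-yl]-2-methylpent-2-en-1-yl acetate | CC(=O)OC/C(C)=C\CC[C@]1(C)[C@@H](C=O)CC2=CCCC(C)(C)[C@@]21C | intermediate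
27 | (1R,2S,7aS)-1-[(3Z)-5-(acetyloxy)-4-methylpent-3-en-1-yl]-1,7,7,7a-tetramethyl-2,3,5,6,7,7a-hexahydro-1H-indene-2-carboxylic acid | CC(=O)OC/C(C)=C\CC[C@]1(C)[C@@H](C(=O)O)CC2=CCCC(C)(C)[C@@]21C | target

Total steps: 20. Longest linear sequence: 20 steps (1 to 27).

Steps most likely to fail

Step 9. The cycloaddition may stall because bonding between the fully substituted carbons C7 and C7a, next to quaternary C1 and with the C7a methyl on the inside of the s-cis diene, is slow. Lewis-acid-induced oligomerisation of the electron-rich diene, or proton loss from the allyl-cation-like species formed after the first bond, could then take over. Fallback, setting out from 10 and returning at 13: the quaternary C7 would be built in two stages with a sterically undemanding alkyne dienophile. Alcohol 10 is esterified with propiolic acid (DCC, DMAP, CH2Cl2, −20 °C) to (1R,2S)-2-allyl-2,3-dimethyl-4-vinylcyclopent-3-en-1-yl prop-2-ynoate F1. Thermal intramolecular Diels–Alder reaction of this alkynoate (toluene, BHT, 110 to 140 °C), a known way to form a quaternary ring-fusion carbon from a 2-methyl-1-vinylcycloalkene, should give 1-allyl-2-hydroxy-1,7a-dimethyl-2,3,5,7a-tetrahydro-1H-indene-7-carboxylic acid 7,2-lactone F2, in which only C7a is newly quaternary. Conjugate reduction with LiBH(s-Bu)3 (THF, −78 °C) and trapping of the lactone enolate with MeI then places hydrogen on C6 and methyl on C7, the bridged ring allowing only one C7 configuration, and the route is rejoined at lactone 13.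

Step 13. The basic ylide may deprotonate C3, which is both α to the ketone and allylic, instead of adding to the crowded carbonyl, so that ketone is returned or its double bond drifts into conjugation. Fallback, setting out from 17 and returning at 18: a Peterson olefination in two operations with a small, hard nucleophile. [Methoxy(trimethylsilyl)methyl]lithium (from MeOCH2SiMe3 and s-BuLi, THF, −78 °C) adds to ketone 17 to give (1S,7aS)-1-allyl-2-[methoxy(trimethylsilyl)methyl]-1,7,7,7a-tetramethyl-2,3,5,6,7,7a-hexahydro-1H-inden-2-ol F3, and KH (THF, rt) then eliminates silanolate to give enol ether 18.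

Step 19. Equilibration at C2 under the mild amine base may remain incomplete, or the acid needed for hydrolysis may ionise or cleave the allylic acetate. Fallback, setting out from 23 and returning at 27: the C2 configuration is settled before the acetate exists. Alcohol 23 is hydrolysed (1 M HCl, THF) and equilibrated under fully reversible protic conditions (K2CO3, MeOH) to (1R,2S,7aS)-1-[(3Z)-5-hydroxy-4-methylpent-3-en-1-yl]-1,7,7,7a-tetramethyl-2,3,5,6,7,7a-hexahydro-1H-indene-2-carbaldehyde F4. Pinnick oxidation gives (1R,2S,7aS)-1-[(3Z)-5-hydroxy-4-methylpent-3-en-1-yl]-1,7,7,7a-tetramethyl-2,3,5,6,7,7a-hexahydro-1H-indene-2-carboxylic acid F5, from which residual C2 epimer can be removed by crystallisation of an amine salt. Acetylation (Ac2O, pyridine, DMAP, then aqueous work-up to hydrolyse the mixed anhydride) gives target 27.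

Further compounds
F1 | step 9 | (1R,2S)-2-allyl-2,3-dimethyl-4-vinylcyclopent-3-en-1-yl prop-2-ynoate | C=CC[C@]1(C)[C@H](OC(=O)C#C)CC(C=C)=C1C
F2 | step 9 | 1-allyl-2-hydroxy-1,7a-dimethyl-2,3,5,7a-tetrahydro-1H-indene-7-carboxylic acid 7,2-lactone | C=CC[C@]1(C)[C@H]2CC3=CCC=C(C(=O)O2)[C@@]31C
F3 | step 13 | (1S,7aS)-1-allyl-2-[methoxy(trimethylsilyl)methyl]-1,7,7,7a-tetramethyl-2,3,5,6,7,7a-hexahydro-1H-inden-2-ol | C=CC[C@]1(C)C(O)(C(OC)[Si](C)(C)C)CC2=CCCC(C)(C)[C@@]21C
F4 | step 19 | (1R,2S,7aS)-1-[(3Z)-5-hydroxy-4-methylpent-3-en-1-yl]-1,7,7,7a-tetramethyl-2,3,5,6,7,7a-hexahydro-1H-indene-2-carbaldehyde | OC/C(C)=C\CC[C@]1(C)[C@@H](C=O)CC2=CCCC(C)(C)[C@@]21C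
F5 | step 19 | (1R,2S,7aS)-1-[(3Z)-5-hydroxy-4-methylpent-3-en-1-yl]-1,7,7,7a-tetramethyl-2,3,5,6,7,7a-hexahydro-1H-indene-2-carboxylic acid | OC/C(C)=C\CC[C@]1(C)[C@@H](C(=O)O)CC2=CCCC(C)(C)[C@@]21C
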